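**Retrosynthetic overview**
1. Target ⇐ Riley α-oxidation at C9 of the 8-ketone. Chalcone arm ⇐ Claisen–Schmidt condensation of an aryl methyl ketone with 4-methoxybenzaldehyde.
2. Dihydrobenzofuran ⇐ C10–O by intramolecular oxa-Michael addition of the phenol to an aristolone-type 9-en-8-one, C1–H by hydrogenation. C1–aryl ⇐ Suzuki coupling of a C1 dienyl triflate with MOM-protected 3-bromo-2,6-dihydroxy-4-methoxyacetophenone.
3. C1 oxygen ⇐ cytochrome P450 monooxygenase allylic hydroxylation of (−)-aristolone.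
4. (−)-Aristolone ⇐ sulfur-ylide gem-dimethylcyclopropanation ⇐ Saegusa dienone ⇐ Robinson annulation on the enolate from Cu-catalysed asymmetric conjugate methylation of 2-methylcyclohexenone.
5. Ring order: ring B → ring A → cyclopropane → arene attached → dihydrofuran ring last.

Assumption: aristolane numbering is used for the terpenoid (C1–C10 decalin, CH3 on C4 and C5, C11(CH3)2 bridging C6/C7) and primed locants count round the aryl ring from the carbon bonded to C1; the ligand enantiomer in step 1 and the P450 variant in step 5 are those found on screening to give 3R and C1 hydroxylation.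

**Step 1**
Reactants: 1 2-methylcyclohex-2-en-1-one
Product: 3 (R)-2,3-dimethylcyclohex-1-en-1-yl acetate, via dimethylaluminium enolate 2 (not isolated)
Conditions: Me3Al (1.4 equiv), CuTC (2 mol %), (R,S,S)-BINOL/bis(1-phenylethyl)amine phosphoramidite (4 mol %), Et2O, −30 °C; then Ac2O, −30 → 23 °C
Reagents that add atoms: trimethylaluminium C[Al](C)C; acetic anhydride CC(=O)OC(C)=O
Why: Cu-catalysed asymmetric conjugate addition of Me3Al sets the first stereocentre C4 (R, sense fixed by the ligand enantiomer, typically ≥93% ee), and O-acetylation traps the aluminium enolate regiospecifically as the tetrasubstituted enol acetate.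

**Step 2**
Reactants: 3 (R)-2,3-dimethylcyclohex-1-en-1-yl acetate; 4 3-(trimethylsilyl)but-3-en-2-one
Product: 7 (4aS,5R)-4a,5-dimethyl-4,4a,5,6,7,8-hexahydronaphthalen-2(3H)-one, via lithium enolate 5 (not isolated), via silyl diketone 6 (not isolated)
Conditions: MeLi (2.05 equiv), THF, 0 °C; 4, −78 → −20 °C; then KOH, MeOH, 65 °C
Reagents that add atoms: none
Why: Robinson annulation in the Stork–Ganem variant: the regiodefined lithium enolate adds to the α-silyl enone anti to the neighbouring C4 methyl (setting quaternary C5 with the two methyls cis), and KOH/MeOH then desilylates and closes ring A by aldol condensation.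

**Step 3**
Reactants: 7 (4aS,5R)-4a,5-dimethyl-4,4a,5,6,7,8-hexahydronaphthalen-2(3H)-one
Product: 9 (4aR,5R)-4a,5-dimethyl-5,6,7,8-tetrahydronaphthalen-2(4aH)-one, via silyl dienol ether 8 (not isolated)
Conditions: LDA, THF, −78 °C, then TMSCl; solvent swap; Pd(OAc)2 (1.05 equiv), MeCN, 23 °C
Reagents that add atoms: none
Why: Kinetic α′-deprotonation at C7 followed by Saegusa–Ito oxidation of the silyl dienol ether installs the C6=C7 double bond regiospecifically and leaves C4/C5 untouched.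

**Step 4**
Reactants: 9 (4aR,5R)-4a,5-dimethyl-5,6,7,8-tetrahydronaphthalen-2(4aH)-one; 10 isopropyldiphenylsulfonium tetrafluoroborate
Product: 12 (−)-aristolone [(4R,5R,6S,7R)-aristol-9-en-8-one], via sulfonium isopropylide 11 (not isolated)
Conditions: 10, LDA, DME, −78 °C; then 9, −78 → −30 °C; recrystallise (pentane) to raise ee
Reagents that add atoms: none
Why: Corey–Chaykovsky-type isopropylidene transfer: the ylide adds to C6, the less substituted enone terminus, on the face opposite the axial C5 methyl and the enolate closes on C11, giving the cis-fused gem-dimethylcyclopropane with C6 (S) and C7 (R).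

**Step 5**
Reactants: 12 (−)-aristolone
Product: 13 (4R,5R,6S,7R)-1-hydroxyaristol-9-en-8-one (C1 epimers, not assigned)
Conditions: cytochrome P450 monooxygenase (P450-BM3 variant from a terpene-hydroxylation panel, cell-free extract), NADP+ (cat.), alcohol dehydrogenase/i-PrOH for NADPH recycling, air, KPi buffer pH 8, 5% DMSO, 25 °C
Reagents that add atoms: dioxygen O=O
Why: P450-catalysed allylic C–H hydroxylation (oxygen-rebound mechanism) picks the only allylic methylene, C1 (γ to the enone, weakest C–H bond), as in enzymatic γ-hydroxylation of isophorone; the configuration of the new carbinol is irrelevant because it is oxidised in step 6.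

**Step 6**
Reactants: 13 (4R,5R,6S,7R)-1-hydroxyaristol-9-en-8-one
Product: 14 (4R,5R,6S,7R)-aristol-9-ene-1,8-dione
Conditions: Dess–Martin periodinane, NaHCO3, CH2Cl2, 0 → 23 °C
Reagents that add atoms: none
Why: Dess–Martin oxidation of the secondary allylic alcohol gives the ene-dione under buffered neutral conditions that leave the cyclopropyl ketone untouched.

**Step 7**
Reactants: 14 (4R,5R,6S,7R)-aristol-9-ene-1,8-dione
Product: 15 (4R,5R,6S,7R)-8-oxoaristola-1,9-dien-1-yl trifluoromethanesulfonate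
Conditions: KHMDS, THF, −78 °C; PhNTf2, −78 → 0 °C
Reagents that add atoms: N-phenylbis(trifluoromethanesulfonimide) O=S(=O)(N(c1ccccc1)S(=O)(=O)C(F)(F)F)C(F)(F)F
Why: Enol triflate formation: the C1 ketone can only enolise toward C2 (C10 is sp2 and the C8 ketone has no enolisable α-hydrogen), so the enolate is trapped on oxygen as a single dienyl triflate.

**Step 8**
Reactants: 16 1-(2,6-dihydroxy-4-methoxyphenyl)ethan-1-one
Product: 17 1-[4-methoxy-2,6-bis(methoxymethoxy)phenyl]ethan-1-one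
Conditions: NaH, MOMCl, DMF, 0 → 23 °C
Reagents that add atoms: chloromethyl methyl ether COCCl
Why: Williamson-type O-alkylation of both phenoxides gives the bis-MOM acetal, masking the acidic phenols for the cross-coupling.

**Step 9**
Reactants: 17 1-[4-methoxy-2,6-bis(methoxymethoxy)phenyl]ethan-1-one
Product: 18 1-[3-bromo-4-methoxy-2,6-bis(methoxymethoxy)phenyl]ethan-1-one
Conditions: NBS (1.0 equiv), MeCN, 0 °C
Reagents that add atoms: N-bromosuccinimide O=C1CCC(=O)N1Br
Why: Electrophilic aromatic bromination occurs at one of the two equivalent ring positions activated by three oxygen substituents, and one equivalent of NBS at 0 °C stops at the monobromide.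

**Step 10**
Reactants: 15 (4R,5R,6S,7R)-8-oxoaristola-1,9-dien-1-yl trifluoromethanesulfonate; 18 1-[3-bromo-4-methoxy-2,6-bis(methoxymethoxy)phenyl]ethan-1-one
Product: 20 (4R,5R,6S,7R)-1-[3-acetyl-6-methoxy-2,4-bis(methoxymethoxy)phenyl]aristola-1,9-dien-8-one, via dienyl boronate 19 (not isolated)
Conditions: B2pin2, PdCl2(dppf) (3 mol %), KOAc, dioxane, 80 °C; then 18, Pd(OAc)2/SPhos (5/10 mol %), K3PO4, H2O, 90 °C
Reagents that add atoms: none
Why: Miyaura borylation of the dienyl triflate followed in the same pot by Suzuki–Miyaura coupling (SPhos copes with the di-ortho-substituted, electron-rich bromide) forms the C1–aryl bond with no stereocentre involved.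

**Step 11**
Reactants: 20 (4R,5R,6S,7R)-1-[3-acetyl-6-methoxy-2,4-bis(methoxymethoxy)phenyl]aristola-1,9-dien-8-one
Product: 22 (4R,5R,6S,7R,10R)-1-(3-acetyl-4-hydroxy-6-methoxyphenyl)-10,2′-epoxyaristol-1-en-8-one, via bisphenol dienone 21 (not isolated)
Conditions: Dowex 50W-X8 (H+), MeOH, 60 °C; filter; Et3N (0.2 equiv), MeOH, 23 °C
Reagents that add atoms: none
Why: Acid-catalysed acetal cleavage frees both phenols, and amine-catalysed intramolecular oxa-Michael addition (5-exo-trig) of the 2′-OH to C10 occurs on the face opposite the gem-dimethylcyclopropane (the face of the C5 methyl), setting the C10–O stereocentre; the 4′-OH cannot reach C10.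

**Step 12**
Reactants: 22 (4R,5R,6S,7R,10R)-1-(3-acetyl-4-hydroxy-6-methoxyphenyl)-10,2′-epoxyaristol-1-en-8-one
Product: 23 (1R,4R,5R,6S,7R,10S)-1-(3-acetyl-4-hydroxy-6-methoxyphenyl)-10,2′-epoxyaristolan-8-one
Conditions: H2 (1 atm), 5% Rh/Al2O3, EtOAc, 23 °C
Reagents that add atoms: none
Why: Heterogeneous syn-hydrogenation of the styrene-type C1=C2 bond from the C9 face, the less hindered one and the only one leading to a cis-fused dihydrobenzofuran, sets C1 (R), and Rh avoids hydrogenolysis of the allylic C10–O bond.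

**Step 13**
Reactants: 23 (1R,4R,5R,6S,7R,10S)-1-(3-acetyl-4-hydroxy-6-methoxyphenyl)-10,2′-epoxyaristolan-8-one
Product: 24 (1R,4R,5R,6S,7R,10S)-1-(3-acetyl-4-hydroxy-6-methoxyphenyl)-10,2′-epoxyaristolan-8-ol (C8 epimers, both converge in step 15)
Conditions: NaBH4 (1.5 equiv), MeOH/THF, −20 °C
Reagents that add atoms: none
Why: Chemoselective borohydride reduction of the C8 ketone (the chelated, doubly ortho-oxygenated aryl ketone is inert) removes the β-aryloxy ketone, so the strongly basic next step cannot open the dihydrofuran by retro-oxa-Michael elimination or condense at C9.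

**Step 14**
Reactants: 24 (1R,4R,5R,6S,7R,10S)-1-(3-acetyl-4-hydroxy-6-methoxyphenyl)-10,2′-epoxyaristolan-8-ol; 25 4-methoxybenzaldehyde
Product: 26 (1R,4R,5R,6S,7R,10S)-1-{4-hydroxy-6-methoxy-3-[(E)-3-(4-methoxyphenyl)prop-2-enoyl]phenyl}-10,2′-epoxyaristolan-8-ol (C8 epimers)
Conditions: KOH (40% aq.), EtOH, 23 °C, 24 h
Reagents that add atoms: none
Why: Claisen–Schmidt (crossed aldol) condensation of the aryl methyl ketone with the non-enolisable aldehyde gives the (E)-chalcone, the thermodynamically favoured alkene geometry.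

**Step 15**
Reactants: 26 (1R,4R,5R,6S,7R,10S)-1-{4-hydroxy-6-methoxy-3-[(E)-3-(4-methoxyphenyl)prop-2-enoyl]phenyl}-10,2′-epoxyaristolan-8-ol
Product: 27 (1R,4R,5R,6S,7R,10S)-1-{4-hydroxy-6-methoxy-3-[(E)-3-(4-methoxyphenyl)prop-2-enoyl]phenyl}-10,2′-epoxyaristolan-8-one
Conditions: Dess–Martin periodinane, NaHCO3, CH2Cl2, 23 °C
Reagents that add atoms: none
Why: Dess–Martin oxidation returns the C8 ketone under neutral conditions that tolerate the chelated phenol and the enone.

**Step 16**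
Reactants: 27 (1R,4R,5R,6S,7R,10S)-1-{4-hydroxy-6-methoxy-3-[(E)-3-(4-methoxyphenyl)prop-2-enoyl]phenyl}-10,2′-epoxyaristolan-8-one
Product: 28 (1R,4R,5R,6S,7R,10S)-1-{4-hydroxy-6-methoxy-3-[(E)-3-(4-methoxyphenyl)prop-2-enoyl]phenyl}-10,2′-epoxyaristolane-8,9-dione (target)
Conditions: SeO2 (2 equiv), 1,4-dioxane/H2O (30:1), 95 °C
Reagents that add atoms: selenium dioxide O=[Se]=O
Why: Riley oxidation: C9 is the only enolisable position of the C8 ketone (C7 is a cyclopropane carbon), the chalcone carbonyl has no α-CH and the non-enolisable 8,9-dione cannot over-oxidise, so SeO2 delivers the target without touching any stereocentre.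

**Compound list**
1 | 2-methylcyclohex-2-en-1-one | CC1=CCCCC1=O | starting material
2 | dimethylaluminium (R)-2,3-dimethylcyclohex-1-en-1-olate | CC1=C(O[Al](C)C)CCC[C@H]1C | intermediate
3 | (R)-2,3-dimethylcyclohex-1-en-1-yl acetate | CC1=C(OC(C)=O)CCC[C@H]1C | intermediate
4 | 3-(trimethylsilyl)but-3-en-2-one | CC(=O)C(=C)[Si](C)(C)C | starting material
5 | lithium (R)-2,3-dimethylcyclohex-1-en-1-olate | CC1=C(O[Li])CCC[C@H]1C | intermediate
6 | (2S,3R)-2,3-dimethyl-2-[3-oxo-2-(trimethylsilyl)butyl]cyclohexan-1-one (both epimers at the silyl carbon) | CC(=O)C(C[C@@]1(C)[C@H](C)CCCC1=O)[Si](C)(C)C | intermediate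
7 | (4aS,5R)-4a,5-dimethyl-4,4a,5,6,7,8-hexahydronaphthalen-2(3H)-one | C12=CC(=O)CC[C@@]2(C)[C@H](C)CCC1 | intermediate
8 | trimethyl{[(4aS,5R)-4a,5-dimethyl-4,4a,5,6,7,8-hexahydronaphthalen-2-yl]oxy}silane | C12=CC(O[Si](C)(C)C)=CC[C@@]2(C)[C@H](C)CCC1 | intermediate
9 | (4aR,5R)-4a,5-dimethyl-5,6,7,8-tetrahydronaphthalen-2(4aH)-one | C12=CC(=O)C=C[C@@]2(C)[C@H](C)CCC1 | intermediate
10 | isopropyldiphenylsulfonium tetrafluoroborate | CC(C)[S+](c1ccccc1)c1ccccc1.F[B-](F)(F)F | starting material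
11 | diphenylsulfonium isopropylide | C[C-](C)[S+](c1ccccc1)c1ccccc1 | intermediate
12 | (−)-aristolone, (4R,5R,6S,7R)-aristol-9-en-8-one | C12=CC(=O)[C@@H]3[C@@H](C3(C)C)[C@@]2(C)[C@H](C)CCC1 | intermediate
13 | (4R,5R,6S,7R)-1-hydroxyaristol-9-en-8-one (C1 epimers) | C12=CC(=O)[C@@H]3[C@@H](C3(C)C)[C@@]2(C)[C@H](C)CCC1O | intermediate
14 | (4R,5R,6S,7R)-aristol-9-ene-1,8-dione | C12=CC(=O)[C@@H]3[C@@H](C3(C)C)[C@@]2(C)[C@H](C)CCC1=O | intermediate
15 | (4R,5R,6S,7R)-8-oxoaristola-1,9-dien-1-yl trifluoromethanesulfonate | C12=CC(=O)[C@@H]3[C@@H](C3(C)C)[C@@]2(C)[C@H](C)CC=C1OS(=O)(=O)C(F)(F)F | intermediate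
16 | 1-(2,6-dihydroxy-4-methoxyphenyl)ethan-1-one | CC(=O)c1c(O)cc(OC)cc1O | starting material
17 | 1-[4-methoxy-2,6-bis(methoxymethoxy)phenyl]ethan-1-one | CC(=O)c1c(OCOC)cc(OC)cc1OCOC | intermediate
18 | 1-[3-bromo-4-methoxy-2,6-bis(methoxymethoxy)phenyl]ethan-1-one | CC(=O)c1c(OCOC)cc(OC)c(Br)c1OCOC | intermediate
19 | (4R,5R,6S,7R)-1-(4,4,5,5-tetramethyl-1,3,2-dioxaborolan-2-yl)aristola-1,9-dien-8-one | C12=CC(=O)[C@@H]3[C@@H](C3(C)C)[C@@]2(C)[C@H](C)CC=C1B1OC(C)(C)C(C)(C)O1 | intermediate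
20 | (4R,5R,6S,7R)-1-[3-acetyl-6-methoxy-2,4-bis(methoxymethoxy)phenyl]aristola-1,9-dien-8-one | C12=CC(=O)[C@@H]3[C@@H](C3(C)C)[C@@]2(C)[C@H](C)CC=C1c1c(OC)cc(OCOC)c(C(C)=O)c1OCOC | intermediate
21 | (4R,5R,6S,7R)-1-(3-acetyl-2,4-dihydroxy-6-methoxyphenyl)aristola-1,9-dien-8-one | C12=CC(=O)[C@@H]3[C@@H](C3(C)C)[C@@]2(C)[C@H](C)CC=C1c1c(OC)cc(O)c(C(C)=O)c1O | intermediate
22 | (4R,5R,6S,7R,10R)-1-(3-acetyl-4-hydroxy-6-methoxyphenyl)-10,2′-epoxyaristol-1-en-8-one | CC(=O)c2c(O)cc(OC)c3c2O[C@]24CC(=O)[C@@H]5[C@@H](C5(C)C)[C@@]2(C)[C@H](C)CC=C34 | intermediate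
23 | (1R,4R,5R,6S,7R,10S)-1-(3-acetyl-4-hydroxy-6-methoxyphenyl)-10,2′-epoxyaristolan-8-one | CC(=O)c2c(O)cc(OC)c3c2O[C@]24CC(=O)[C@@H]5[C@@H](C5(C)C)[C@@]2(C)[C@H](C)CC[C@H]34 | intermediate
24 | (1R,4R,5R,6S,7R,10S)-1-(3-acetyl-4-hydroxy-6-methoxyphenyl)-10,2′-epoxyaristolan-8-ol (C8 epimers) | CC(=O)c2c(O)cc(OC)c3c2O[C@]24CC(O)[C@@H]5[C@@H](C5(C)C)[C@@]2(C)[C@H](C)CC[C@H]34 | intermediate
25 | 4-methoxybenzaldehyde | COc1ccc(C=O)cc1 | starting material
26 | (1R,4R,5R,6S,7R,10S)-1-{4-hydroxy-6-methoxy-3-[(E)-3-(4-methoxyphenyl)prop-2-enoyl]phenyl}-10,2′-epoxyaristolan-8-ol (C8 epimers) | COc1ccc(/C=C/C(=O)c2c(O)cc(OC)c3c2O[C@]24CC(O)[C@@H]5[C@@H](C5(C)C)[C@@]2(C)[C@H](C)CC[C@H]34)cc1 | intermediate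
27 | (1R,4R,5R,6S,7R,10S)-1-{4-hydroxy-6-methoxy-3-[(E)-3-(4-methoxyphenyl)prop-2-enoyl]phenyl}-10,2′-epoxyaristolan-8-one | COc1ccc(/C=C/C(=O)c2c(O)cc(OC)c3c2O[C@]24CC(=O)[C@@H]5[C@@H](C5(C)C)[C@@]2(C)[C@H](C)CC[C@H]34)cc1 | intermediate
28 | (1R,4R,5R,6S,7R,10S)-1-{4-hydroxy-6-methoxy-3-[(E)-3-(4-methoxyphenyl)prop-2-enoyl]phenyl}-10,2′-epoxyaristolane-8,9-dione | COc1ccc(/C=C/C(=O)c2c(O)cc(OC)c3c2O[C@]24C(=O)C(=O)[C@@H]5[C@@H](C5(C)C)[C@@]2(C)[C@H](C)CC[C@H]34)cc1 | target

**Totals and risks**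
Total step count: 16. Longest linear sequence: 14 steps (steps 1–7 and 10–16); the arene branch (steps 8–9) joins at step 10.

Most likely to fail, first: step 5. No screened P450 variant may give enough activity or C1 selectivity on the bulky, poorly soluble tricycle 12. The fallback sets out from 12 and is purely chemical: soft enolisation (TBSOTf, Et3N, CH2Cl2, 0 °C; only γ-deprotonation at C1 is possible) gives 8-(tert-butyldimethylsilyloxy)aristola-1(10),8-diene F1. Peracid oxidation of F1 (m-CPBA, NaHCO3, CH2Cl2, −20 °C; HF·pyridine work-up) attacks the γ-carbon C1 (vinylogous Rubottom oxidation, as known for steroidal dienol ethers) and comes back at 13, from which step 6 continues.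

Second: step 10. Borylation of the dienyl triflate and coupling with a di-ortho-substituted, electron-rich bromide may stall or protodeboronate. The fallback reverses the roles of the partners (Negishi coupling) and sets out from 17 and 15: NIS (MeCN, 23 °C) converts 17 into 1-[3-iodo-4-methoxy-2,6-bis(methoxymethoxy)phenyl]ethan-1-one F2. Zinc insertion (Zn dust, LiCl, THF, 50 °C; the ketone is tolerated) then gives [3-acetyl-6-methoxy-2,4-bis(methoxymethoxy)phenyl]zinc iodide F3, which is coupled with triflate 15 (Pd(OAc)2/SPhos, THF, 60 °C) and comes back at 20.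

Third: step 16. The hot, acidic SeO2 medium may reopen the β-aryloxy ketone or convert the neopentyl C9 methylene only slowly. The fallback sets out from 27 and oxidises C9 through the enol ether: TBSOTf/Et3N (CH2Cl2, −20 °C) gives the 8,4′-bis(tert-butyldimethylsilyloxy)-8-ene derivative of 27 F4 (silyl enol ether toward C9, the only enolisable side, plus aryl silyl ether). Rubottom oxidation (DMDO, acetone, −40 °C; then HF·pyridine) gives the 9-hydroxy derivative of 27 F5, and Dess–Martin periodinane oxidises F5 to the dione, coming back at 28.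

**Further compounds**
F1 | step 5 | 8-(tert-butyldimethylsilyloxy)aristola-1(10),8-diene (stereocentres as in 12) | C1=2C=C(O[Si](C)(C)C(C)(C)C)[C@@H]3[C@@H](C3(C)C)[C@@]1(C)[C@H](C)CCC=2
F2 | step 10 | 1-[3-iodo-4-methoxy-2,6-bis(methoxymethoxy)phenyl]ethan-1-one | CC(=O)c1c(OCOC)cc(OC)c(I)c1OCOC
F3 | step 10 | [3-acetyl-6-methoxy-2,4-bis(methoxymethoxy)phenyl]zinc iodide | CC(=O)c1c(OCOC)cc(OC)c([Zn]I)c1OCOC
F4 | step 16 | 8,4′-bis(tert-butyldimethylsilyloxy)-8-ene derivative of 27 (stereocentres as in 27) | COc1ccc(/C=C/C(=O)c2c(O[Si](C)(C)C(C)(C)C)cc(OC)c3c2O[C@]24C=C(O[Si](C)(C)C(C)(C)C)[C@@H]5[C@@H](C5(C)C)[C@@]2(C)[C@H](C)CC[C@H]34)cc1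
F5 | step 16 | 9-hydroxy derivative of 27 (C9 epimers, other stereocentres as in 27) | COc1ccc(/C=C/C(=O)c2c(O)cc(OC)c3c2O[C@]24C(O)C(=O)[C@@H]5[C@@H](C5(C)C)[C@@]2(C)[C@H](C)CC[C@H]34)cc1
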